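What stays in the flask at the end is a leftover: target is made and lost at once, so I reckoned what stands, not what was made.

    reagent in the reaction phase ⇌ reagent in the second phase, rate k1*([reagent in the reaction phase] - [reagent in the second phase]/K1) per volume of the first phase (K1 = 1.2, k1 = 0.301 /min)
    substrate + reagent in the reaction phase → target (k2 = 0.184 /M/min)
    target ⇌ product in the second phase, rate k3*([target] - [product in the second phase]/K3) per volume of the first phase (K3 = 0.400, k3 = 0.00225 /min)
    target → decomposed product (k4 = 0.0150 /min)
    target → over-reaction product (k5 = 0.0121 /min)
    reagent in the reaction phase ⇌ dormant form (K6 = 0.58, k6 = 0.00191 /min)
    substrate + target → side product (k7 = 0.202 /M/min)

substrate 10 mM; reagent in the second phase 20.0 mM; time 5.0 h; volume of the second phase over the first 0.50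

- percent here means substrate units held: one side product counts as two
- what is said of target includes product in the second phase
- in the second phase: reagent in the second phase, product in the second phase; everything else is in the first
- charges count per volume of the first phase; a concentration in a rate is the amount of a species over the volume of its own phase; every rate counts per litre of the first phase
- run time (flask): 5.0 h

- alder: doubling the transfer coefficient of step 1, all else as stated
- larch: doubling the amount of reagent in the second phase, all else as stated
- maple: doubling the transfer coefficient of step 3, all else as stated

* the target and product in the second phase together standing at 5.0 h, as a percentage of the substrate charged
* the change that raises the amount of target and product in the second phase together at 5.0 h, in percent of the substrate charged most ("none" if none brings more than 2 percentage points) (alder / larch / maple / none)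
* amount of target and product in the second phase together at 5.0 h, in percent of the substrate charged, after maple

Early on, target simply piles up; later it stands level with its making, and the two ends join after a short while. The decomposition and over-reaction steps take a fixed fraction of reaction-phase target each minute, so I used the holding time, one over the sum of their constants, 36.9 min. Its half-life of 0.426 h is shorter than the run, so near the end target should stand at making rate times holding time (quasi-steady state). The second phase can add a share of 0.200 on top.

Reagent first shares out between the phases, which leaves 12.5 mM in the reaction phase. I then bracketed the end:

Lowest substrate, with reagent held at that level: 5.02 mM.

Lowest reagent, with that much consumed and the rest shared with the dormant form: 6.89 mM.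

Highest substrate, with reagent held at that low level: 6.84 mM.

Highest reagent, with none consumed and none passed into the dormant form: 12.5 mM.

Floor, lows multiplied with the rate constant and holding time: 2.35%.

Ceiling, highs likewise, with the second-phase share added: 6.96%.

The forecast said 4.05%, between 3.8% and 4.3%, inside my bracket , on the ground “so it sits near quasi-steady state”. It chose none and gave 4.08% after maple.

The flask gave 4.01%, with none as the best change and 4.02% after maple; larch brought 1.4 percentage points. At 5.00 h reaction-phase target was being made at 0.913 of the rate it was used. The end readings of substrate and reagent, times the holding time and with the second-phase share, give 3.66%.

The same flask read at 20 h holds 19.7% substrate and 5.54 mM reagent in the reaction phase, so the same reckoning gives 0.889%. The computed result there is 0.945%.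

The numbers of this flask belong to no real substance; what happens was integrated by code.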